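Assumption (remark on the chemistry): the target SMILES contains no stereocentre, no stereogenic double bond and no resolvable axis. Compound 12 is achiral, so "single enantiomer" calls for no stereocontrol. The only stereocentres on the route are the two bridgeheads of the transient adduct 8, and they are erased in the same flask.

Locants used throughout:
- Ring A is the acyl ring: A-C1 bears the ester carbonyl, A-C2 OH, A-C3 Cl, A-C4 OMe, A-C5 H, A-C6 propyl.
- Ring B is the phenol/acid ring: B-C1 CO2H, B-C2 OH, B-C3 H, B-C4 O-acyl, B-C5 H, B-C6 propyl.

## Analysis of the target

Compound 12 is a didepside: two benzene rings joined by one aryl ester, from the carbonyl on A-C1 to the oxygen on B-C4, with no further ring and no stereocentre. The problem is therefore purely one of regiochemistry and chemoselectivity. The hardest feature is the chlorine on A-C3, wedged between A-C2–OH and A-C4–OMe. A-C3 and A-C5 are activated by the same two oxygens, and B-C3 and B-C5 are activated as well, so an electrophilic chlorination has four candidate positions and no structural reason to choose A-C3. The second difficulty is the ester carbonyl. It is flanked by A-C2–OH and the A-C6 propyl group, so acyl transfer from a finished ring A acid to a weakly nucleophilic phenol is hindered. Three phenolic oxygens and one carboxylic acid must also be told apart, since only A-O4 carries a methyl group. The depside ester is cleaved by hydroxide or alkoxide, the salicylic-type acid on ring B decarboxylates on heating or in strong acid, and the aryl chloride is reducible. This narrows the choice of final steps. The feature that invites the chosen move is the sequence A-C2(O)–A-C3(Cl)–A-C4(O)–A-C5(H), which is the dienol form of a 2-chloro-1,3-dione. The remaining pair, A-C1(C=O)–A-C6(propyl), is the triple bond of a hex-2-ynoate. Ring A can thus be written as a [4+2] adduct in which the chlorine never has to be placed on an arene.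

## Retrosynthetic reasoning

**12 ⇒ 11.** The benzyl–oxygen bond of the ring B ester is cut last. The free acid is the most fragile function (decarboxylation, interference with every alkylation), and a benzyl ester is removed under neutral conditions that leave the depside ester alone. The forward reaction must cleave a benzylic C–O bond without touching A-C3–Cl.

**11 ⇒ 10.** The O–CH3 bond on A-O4 is cut. In 10 the phenols on A-C2 and B-C2 are both locked in six-membered hydrogen bonds to an ester carbonyl, and A-O4–H is the only free phenol, so one alkylation should suffice. The methyl group is not carried through the ring construction, because the two oxygens of the symmetric dione 5 offer no handle by which one could be methylated and the other silylated in the required sense.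

**10 ⇒ 4 + 6 (key disconnection).** Ring A is cut at A-C1–A-C2 and at A-C5–A-C6. This separates a four-carbon unit (A-C2 to A-C5, with both oxygens and the chlorine) from a two-carbon unit (A-C1 and A-C6, with the ester and the propyl group).
- The four-carbon unit is the s-cis-locked diene 6. Its extra CH2–CMe2 bridge serves only to be expelled as a volatile alkene on aromatisation.
- The two-carbon unit is the ynoate 4, which is already bound to B-O4.
- The cut is made here because it places all six substituents of ring A in one event through the polarity of the two partners, and the chlorine comes in on a carbon where its position is unambiguous.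
- The forward reaction has to achieve a regioselective cycloaddition to a β-alkyl ynoate and a cycloreversion, without harming two esters.

**4 ⇒ 2 + 3.** The acyl C–O bond of the future depside is cut at a stage where the acid is the linear, unhindered 3. The two ortho substituents that make depside couplings slow do not exist yet. The forward reaction has to acylate B-O4 and leave the chelated B-O2 alone.

**2 ⇒ 1 and 6 ⇒ 5.** Compound 2 is the benzyl ester of commercial 1. Compound 6 is the double silyl enol ether of commercial 5, in which the chlorine already sits on the carbon between the two oxygenated carbons. Both are single operations, so the precursors of the key step cost three steps in total.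

## Alternatives that were turned down

**Alternative 1: the textbook cut at the acyl C–O bond of the depside, between two finished arenes.**
- Forward key step: 3-chloro-2-hydroxy-4-methoxy-6-propylbenzoic acid A1 is activated (carbodiimide or mixed anhydride) and joined to B-O4 of 2 to give 11.
- It leaves the real problem untouched. A1 must be made by chlorinating an arene in which A-C3 and A-C5 are both ortho/para to the same two oxygens, so a separation of isomers must be expected.
- Making A1 also needs a selective methylation and the hydrolysis of a di-ortho-substituted ester.
- The coupling then pushes a weak phenol nucleophile onto a carbonyl flanked by OH and propyl, while the free A-O2–H can self-condense.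
- The route is longer, and its hardest selectivity rests on nothing in the structure.

**Alternative 2: biomimetic polyketide folding, cutting the depside C–O bond and A-C1–A-C6 together.**
- Forward key step: 6-(1-chloro-2,4-dioxoheptyl)-2,2-dimethyl-4H-1,3-dioxin-4-one A2 is heated with 2. Cycloreversion and ketene capture give the open-chain aryl 4-chloro-3,5,7-trioxodecanoate A3, and an aldol condensation of chain C2 onto chain C7 aromatises it to 10.
- The idea is attractive, but in A3 the chlorine sits on an sp3 carbon between two carbonyl groups.
- That C–H is the most acidic of the chain, so base parks the charge at chain C4 and away from C2, which must be the nucleophile.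
- Whenever chain C6 enolises instead, its oxygen is placed for a 5-exo-tet displacement of chloride.
- The aryloxide is a good leaving group, so a Claisen-type closure (chain C6 onto C1) and E1cB loss of 2 compete with the aldol mode.
- A2 itself needs two low-temperature acylations of chlorinated dienolates. The risk would sit in several places at once.

**Alternative 3: cutting A-C3–Cl last.**
- Forward key step: the complete chlorine-free depside, benzyl 2-hydroxy-4-[(2-hydroxy-4-methoxy-6-propylbenzoyl)oxy]-6-propylbenzoate A4, is treated with an electrophilic chlorine source, possibly with an ortho-directing catalyst, to give 11.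
- Four activated C–H positions compete (A-C3, A-C5, B-C3, B-C5).
- The phenol that should direct to A-C3 is tied up in a hydrogen bond to the depside carbonyl and cannot bind a directing catalyst well.
- A-C5 is para to that phenol and no less activated.
- The isomers would differ only in the position of one chlorine on a late, valuable intermediate. The step count is short, but the outcome has no structural guarantee.

Key step: step 4

## Route

Step 1
Reactants: 1 2,4-dihydroxy-6-propylbenzoic acid (divaric acid)
Product: 2 benzyl 2,4-dihydroxy-6-propylbenzoate
Conditions: BnBr (1.05 equiv), KHCO3 (1.1 equiv), DMF, rt to 40 °C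
Reagents that add atoms: benzyl bromide, BrCc1ccccc1
Why: Carboxylate alkylation (SN2); hydrogen carbonate deprotonates the carboxylic acid but not the phenols, so benzylation should stop at the ester, and the mild temperature avoids decarboxylation of 1.

Step 2
Reactants: 2 benzyl 2,4-dihydroxy-6-propylbenzoate; 3 hex-2-ynoic acid
Product: 4 benzyl 4-(hex-2-ynoyloxy)-2-hydroxy-6-propylbenzoate
Conditions: DCC (1.1 equiv), DMAP (5 mol %), CH2Cl2, 0 °C to rt
Reagents that add atoms: none
Why: Steglich esterification, the usual way to aryl alkynoates; B-O2–H is chelated to the benzyl ester carbonyl and crowded, so only B-O4 should be acylated, and the carbonyl of 3 is unhindered. The low DMAP loading and low temperature limit conjugate addition to the ynoate.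

Step 3
Reactants: 5 2-chloro-5,5-dimethylcyclohexane-1,3-dione
Product: 6 2-chloro-5,5-dimethyl-1,3-bis(trimethylsilyloxy)cyclohexa-1,3-diene
Conditions: TMSOTf (2.3 equiv), Et3N (2.6 equiv), Et2O, 0 °C to rt; salt layer removed, Kugelrohr distillation, used at once
Reagents that add atoms: trimethylsilyl trifluoromethanesulfonate, C[Si](C)(C)OS(=O)(=O)C(F)(F)F
Why: Soft enolisation and O-silylation of a 1,3-diketone with a silyl triflate and a tertiary amine; the enol is silylated first, then O-silylation of the remaining carbonyl gives a symmetric bis(silyloxy)allyl cation that loses a proton from either flanking CH2 to give the same diene. The chlorine stays on an sp2 carbon throughout and cannot migrate.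

Step 4
Reactants: 4 benzyl 4-(hex-2-ynoyloxy)-2-hydroxy-6-propylbenzoate; 6 2-chloro-5,5-dimethyl-1,3-bis(trimethylsilyloxy)cyclohexa-1,3-diene
Product: 10 benzyl 4-[(3-chloro-2,4-dihydroxy-6-propylbenzoyl)oxy]-2-hydroxy-6-propylbenzoate, via B-ring silyl ether 7 (not isolated), via bicyclooctadiene adduct 8 (not isolated), via tris(silyl ether) 9 (not isolated)
Conditions: BSA (1.2 equiv), PhMe, 60 °C, then volatiles removed in vacuo; 6 (4 equiv), neat, 140 °C, sealed tube, Ar; then 1 M HCl, THF, rt
Reagents that add atoms: none
Why: This is a Diels–Alder/retro-Diels–Alder benzannulation (Alder–Rickert reaction), whose closest known form is the union of 5,5-dimethyl-1,3-bis(silyloxy)cyclohexa-1,3-dienes with 2-alkynoate esters to give 6-alkyl-2,4-dihydroxybenzoates. After BSA has capped the chelated ring B phenol (7), so that no acidic proton consumes the diene, the s-cis-locked, electron-rich 6 adds suprafacially across the electron-poor triple bond in a normal-electron-demand [4+2] and gives the bicyclo[2.2.2]octa-2,5-diene 8. At the same temperature 8 undergoes cycloreversion, the CH2–CMe2 bridge leaves as isobutene, ring A appears as the aromatic tris(silyl ether) 9, and dilute acid frees the three phenols. Ring A is thus closed by one intermolecular six-electron cycloaddition that forms A-C1–A-C2 and A-C5–A-C6 together, and no other ring is formed. The selectivity the step needs is regioselectivity: both silyloxy groups of 6 polarise the diene towards its unsubstituted terminus C4, which bonds to the electrophilic, propyl-bearing β-carbon of the ynoate, while the oxygenated terminus C1 bonds to the α-carbon, so that one OH ends ortho and the other para to the ester and the chlorine of diene C2 can only land on A-C3. The aryl ester lowers the LUMO of the ynoate relative to an alkyl ester, which should offset the small HOMO-lowering effect of the chlorine. The two bridgehead stereocentres of 8 (racemic) vanish on aromatisation, so no stereocontrol is needed. Loss of a gas and gain of aromaticity make the sequence irreversible, and the benzyl ester, the aryl ester and arene B are not dienophiles and should survive neutral heating.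

Step 5
Reactants: 10 benzyl 4-[(3-chloro-2,4-dihydroxy-6-propylbenzoyl)oxy]-2-hydroxy-6-propylbenzoate
Product: 11 benzyl 4-[(3-chloro-2-hydroxy-4-methoxy-6-propylbenzoyl)oxy]-2-hydroxy-6-propylbenzoate
Conditions: MeI (1.1 equiv), K2CO3 (1.0 equiv), dry acetone, rt
Reagents that add atoms: iodomethane, CI
Why: Williamson-type O-alkylation; A-O4–H is the only phenol not locked in a hydrogen bond to an ester carbonyl and is the most acidic one (ortho chlorine, para acyl group), so one equivalent of weak base should form only this phenoxide. Dry acetone at room temperature leaves the depside ester intact.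

Step 6
Reactants: 11 benzyl 4-[(3-chloro-2-hydroxy-4-methoxy-6-propylbenzoyl)oxy]-2-hydroxy-6-propylbenzoate
Product: 12 3-chlorodivaricatic acid, 4-[(3-chloro-2-hydroxy-4-methoxy-6-propylbenzoyl)oxy]-2-hydroxy-6-propylbenzoic acid
Conditions: H2 (1 atm), 10 % Pd/C, EtOAc, rt, stopped after one equivalent of H2
Reagents that add atoms: none
Why: Catalytic hydrogenolysis of a benzyl ester; the benzylic C–O bond is cleaved much faster than a C–Cl bond on an electron-rich arene when no base is present to take up HCl. The neutral medium spares the depside ester and the decarboxylation-prone acid.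

## Compound list

1 | 2,4-dihydroxy-6-propylbenzoic acid (divaric acid) | CCCc1cc(O)cc(O)c1C(=O)O | starting material
2 | benzyl 2,4-dihydroxy-6-propylbenzoate | CCCc1cc(O)cc(O)c1C(=O)OCc1ccccc1 | intermediate
3 | hex-2-ynoic acid | CCCC#CC(=O)O | starting material
4 | benzyl 4-(hex-2-ynoyloxy)-2-hydroxy-6-propylbenzoate | CCCC#CC(=O)Oc1cc(O)c(C(=O)OCc2ccccc2)c(CCC)c1 | intermediate
5 | 2-chloro-5,5-dimethylcyclohexane-1,3-dione | CC1(C)CC(=O)C(Cl)C(=O)C1 | starting material
6 | 2-chloro-5,5-dimethyl-1,3-bis(trimethylsilyloxy)cyclohexa-1,3-diene | CC1(C)CC(O[Si](C)(C)C)=C(Cl)C(O[Si](C)(C)C)=C1 | intermediate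
7 | benzyl 4-(hex-2-ynoyloxy)-6-propyl-2-(trimethylsilyloxy)benzoate | CCCC#CC(=O)Oc1cc(O[Si](C)(C)C)c(C(=O)OCc2ccccc2)c(CCC)c1 | intermediate (not isolated)
8 | 4-[(benzyloxy)carbonyl]-3-propyl-5-(trimethylsilyloxy)phenyl 6-chloro-8,8-dimethyl-3-propyl-1,5-bis(trimethylsilyloxy)bicyclo[2.2.2]octa-2,5-diene-2-carboxylate (racemic, transient) | CCCC1=C(C(=O)Oc3cc(O[Si](C)(C)C)c(C(=O)OCc4ccccc4)c(CCC)c3)C2(O[Si](C)(C)C)CC(C)(C)C1C(O[Si](C)(C)C)=C2Cl | intermediate (not isolated)
9 | benzyl 4-{[3-chloro-6-propyl-2,4-bis(trimethylsilyloxy)benzoyl]oxy}-6-propyl-2-(trimethylsilyloxy)benzoate | CCCc1cc(O[Si](C)(C)C)c(Cl)c(O[Si](C)(C)C)c1C(=O)Oc1cc(O[Si](C)(C)C)c(C(=O)OCc2ccccc2)c(CCC)c1 | intermediate (not isolated)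
10 | benzyl 4-[(3-chloro-2,4-dihydroxy-6-propylbenzoyl)oxy]-2-hydroxy-6-propylbenzoate | CCCc1cc(O)c(Cl)c(O)c1C(=O)Oc1cc(O)c(C(=O)OCc2ccccc2)c(CCC)c1 | intermediate
11 | benzyl 4-[(3-chloro-2-hydroxy-4-methoxy-6-propylbenzoyl)oxy]-2-hydroxy-6-propylbenzoate | CCCc1cc(OC)c(Cl)c(O)c1C(=O)Oc1cc(O)c(C(=O)OCc2ccccc2)c(CCC)c1 | intermediate
12 | 3-chlorodivaricatic acid | CCCc1cc(OC(=O)c2c(CCC)cc(OC)c(Cl)c2O)cc(O)c1C(=O)O | target

## Step count and least certain steps

Total step count: 6. Longest linear sequence: 5 steps (steps 1, 2, 4, 5, 6). Step 3 is a one-step side branch.

**Step 4 (key step).**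
- What may go wrong: the cycloaddition may be too slow compared with the thermal decay of the reactants.
  - The chlorine lowers the diene HOMO somewhat.
  - The forming A-C5–A-C6 bond is crowded by the propyl group and the gem-dimethyl bridge.
  - During long heating with a large excess of a nucleophilic, silylating diene, the activated aryl ester may transfer its acyl group or be cleaved.
  - The valuable ynoate cannot be used in excess.
- Fallback (sets out from 3 and 6, comes back at 11): ring A is built first on a simple alkyl ynoate, the exact substrate class of the known reaction. That ynoate can be taken in excess and heated harder, and the ester bond is made afterwards.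
  - Acid 3 is benzylated (BnBr, K2CO3, DMF) to benzyl hex-2-ynoate F1.
  - F1 is heated neat with 6 and worked up with dilute acid to give benzyl 3-chloro-2,4-dihydroxy-6-propylbenzoate F2.
  - MeI/K2CO3 gives benzyl 3-chloro-2-hydroxy-4-methoxy-6-propylbenzoate F3.
  - Hydrogenolysis gives 3-chloro-2-hydroxy-4-methoxy-6-propylbenzoic acid F4 (identical with A1).
  - F4 is joined to B-O4 of 2 with trifluoroacetic anhydride in toluene to give 11.
  - The chlorine position is still set by 5. Only the convergence is given up.

**Step 3.**
- What may go wrong: the second enol silylation may stay incomplete, because the chlorine lowers the basicity of the vinylogous ester carbonyl that the silyl triflate has to activate. The product may also hydrolyse during isolation.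
- Fallback (sets out from 5, comes back at 10): irreversible hard enolisation of a purified intermediate replaces soft enolisation.
  - Compound 5 is converted with TBSCl/imidazole into the isolable vinylogous silyl ester 3-(tert-butyldimethylsilyloxy)-2-chloro-5,5-dimethylcyclohex-2-en-1-one F5.
  - Kinetic deprotonation at C6 (LDA, THF, −78 °C) and trapping with TMSCl give the mixed diene 1-(tert-butyldimethylsilyloxy)-2-chloro-5,5-dimethyl-3-(trimethylsilyloxy)cyclohexa-1,3-diene F6.
  - F6 takes the place of 6 in the cycloaddition with 7, and buffered fluoride (TBAF/AcOH) in place of dilute acid returns 10.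

**Step 5.**
- What may go wrong: site selectivity may be lost through alkylation of a chelated phenol, which the ortho chlorine makes more acidic. The base may also promote cleavage or migration of the depside acyl group.
- Fallback (sets out from 4, comes back at 11, bypassing 6 and 10): the methyl ether is brought in with the diene, so no phenol has to be alkylated.
  - Commercial methyl 2-chloro-3-oxobutanoate is converted with trimethyl orthoformate and catalytic acid into methyl 2-chloro-3-methoxybut-2-enoate F7 (E/Z mixture).
  - γ-Deprotonation (LDA, −78 °C) and O-silylation (TMSCl) give the vinylketene acetal 2-chloro-1,3-dimethoxy-1-(trimethylsilyloxy)buta-1,3-diene F8.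
  - The [4+2] cycloaddition of F8 to 7 (made from 4 as in step 4) has the same polarity match. Aromatisation then occurs by loss of methanol rather than by cycloreversion, and acid work-up should give 11 directly.

**Step 6.**
- What may go wrong: hydrodechlorination at A-C3 may compete with debenzylation if the reaction is run too long or on a very active catalyst.
- Fallback (sets out from 11, comes back at 12, no new compound): heterolytic rather than reductive cleavage. BCl3 with pentamethylbenzene as cation scavenger in CH2Cl2 at −78 °C removes the benzyl group by a Lewis-acid pathway that cannot touch an aryl chloride. The A-C4 methoxy group has no neighbouring carbonyl for chelation-assisted cleavage and should persist at this temperature.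

## Further compounds

F1 | step 4 | benzyl hex-2-ynoate | CCCC#CC(=O)OCc1ccccc1
F2 | step 4 | benzyl 3-chloro-2,4-dihydroxy-6-propylbenzoate | CCCc1cc(O)c(Cl)c(O)c1C(=O)OCc1ccccc1
F3 | step 4 | benzyl 3-chloro-2-hydroxy-4-methoxy-6-propylbenzoate | CCCc1cc(OC)c(Cl)c(O)c1C(=O)OCc1ccccc1
F4 | step 4 | 3-chloro-2-hydroxy-4-methoxy-6-propylbenzoic acid | CCCc1cc(OC)c(Cl)c(O)c1C(=O)O
F5 | step 3 | 3-(tert-butyldimethylsilyloxy)-2-chloro-5,5-dimethylcyclohex-2-en-1-one | CC1(C)CC(=O)C(Cl)=C(O[Si](C)(C)C(C)(C)C)C1
F6 | step 3 | 1-(tert-butyldimethylsilyloxy)-2-chloro-5,5-dimethyl-3-(trimethylsilyloxy)cyclohexa-1,3-diene | CC1(C)CC(O[Si](C)(C)C(C)(C)C)=C(Cl)C(O[Si](C)(C)C)=C1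
F7 | step 5 | methyl 2-chloro-3-methoxybut-2-enoate (E/Z mixture) | COC(=O)C(Cl)=C(C)OC
F8 | step 5 | 2-chloro-1,3-dimethoxy-1-(trimethylsilyloxy)buta-1,3-diene (E/Z mixture) | C=C(OC)C(Cl)=C(OC)O[Si](C)(C)C
F0 | step 6 | none | none
A1 | alternative 1 | 3-chloro-2-hydroxy-4-methoxy-6-propylbenzoic acid | CCCc1cc(OC)c(Cl)c(O)c1C(=O)O
A2 | alternative 2 | 6-(1-chloro-2,4-dioxoheptyl)-2,2-dimethyl-4H-1,3-dioxin-4-one (racemic, enolisable) | CCCC(=O)CC(=O)C(Cl)C1=CC(=O)OC(C)(C)O1
A3 | alternative 2 | 4-[(benzyloxy)carbonyl]-3-hydroxy-5-propylphenyl 4-chloro-3,5,7-trioxodecanoate (racemic, enolisable) | CCCC(=O)CC(=O)C(Cl)C(=O)CC(=O)Oc1cc(O)c(C(=O)OCc2ccccc2)c(CCC)c1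
A4 | alternative 3 | benzyl 2-hydroxy-4-[(2-hydroxy-4-methoxy-6-propylbenzoyl)oxy]-6-propylbenzoate | CCCc1cc(OC)cc(O)c1C(=O)Oc1cc(O)c(C(=O)OCc2ccccc2)c(CCC)c1
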